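A closed flask and a stirred tank given the same charge for the same 1.0 h differ in this: the closed flask moves from stage to stage, while the tank stays at one stage.

| flask | G | D | remark | time |
|---|---|---|---|---|
| beta | 17 mM | 34 mM | run made earlier |  |
| eta | 8.5 mM | 34 mM | run made earlier |  |
| delta | 34 mM | 34 mM | run made earlier |  |
| north-west | 17 mM | 34.0 mM | everything together in a closed stirred flask, run for 1.0 h | 1.0 h |
| east | 17 mM | 34.0 mM | one stirred flow tank at steady state, fed with the mixture as stated, mean residence time 1.0 h |  |
| south-west | 17 mM (fed, over 0.500 h) | 34.0 mM | all but G at the start; G goes in evenly over 0.500 h, the run ends at 1.0 h | 1.0 h |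
| west | 17 mM | 34.0 mM (fed, over 0.500 h) | all but D at the start; D goes in evenly over 0.500 h, the run ends at 1.0 h | 1.0 h |

- beta (time / min: E / %, L / %, Z / %): 8.00: 18.8, 4.5, 6.9; 15.0: 16.2, 11.3, 15.2; 25.0: 12.1, 13.5, 21.2; 30.0: 10.9, 15.0, 23.6; 40.0: 9.1, 13.8, 28.0; 50.0: 9.2, 13.0, 32.4; 60.0: 8.7, 12.8, 34.9
- eta (time / min: E / %, L / %, Z / %): 6.00: 19.8, 4.6, 5.5; 8.00: 21.5, 6.5, 9.0; 12.0: 20.8, 11.2, 13.7; 20.0: 16.0, 16.9, 22.4; 30.0: 12.7, 21.0, 31.6; 50.0: 9.4, 22.2, 41.2; 80.0: 6.7, 20.0, 52.6
- delta (time / min: E / %, L / %, Z / %): 6.00: 16.2, 3.1, 3.9; 8.00: 17.4, 4.7, 6.4; 12.0: 14.8, 6.4, 8.7; 20.0: 11.6, 7.8, 13.4; 30.0: 8.7, 9.7, 16.6; 50.0: 8.7, 8.6, 22.2; 80.0: 7.2, 4.8, 26.2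

(each reading ± 0.5 percentage points)

- the stated concentrations are those of everything mixed, before any reaction; amounts are the same in each set-up
- what was read earlier has a scatter of 0.5 percentage points, one standard deviation
- the feed brings no volume worth counting
- the earlier runs were made in a closed, stirred flask

- the set-up with the highest share of E in all that became E or L or Z, at the outlet or at the end ("none" if the first two lie within 2 percentage points) (north-west / east / south-west / west / none)
- share of E in all that became E or L or Z, at the outlet or at the end, north-west
- share of E in all that became E or L or Z, at the outlet or at the end, east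
- share of E in all that became E or L or Z, at the outlet or at the end, south-west
- share of E in all that became E or L or Z, at the outlet or at the end, west

North-west has the [G] and [D] of the beta run and ends at its last reading, so we read its share there: 15.4%. East needs a balance. In a steady tank, the L and Z leaving per hour were made, net, from the E standing there. So the share is one over one plus the residence time multiplied by the L and Z made per hour per E standing.

As a first link, the beta run from 30.0 min to 60.0 min gives 1.86 h⁻¹, hence a share of 35.0%. The weak link is the assumption that the tank stands at that late stage, so we put this back through the same balance on G. With a rate proportional to the G remaining, conversion in a tank is rate times residence time over one plus that product. The late net G rate of 0.293 h⁻¹ gives 22.7%, less than the 49.5% converted at 30.0 min. The tank therefore stands earlier. The stretch from 8.00 min to 15.0 min, with 1.69 h⁻¹, overshoots at 62.8%, more than the 42.7% converted at 15.0 min, so we bracket the tank between the 15.0 min and 30.0 min readings. Between those readings, the beta run gives 3.57 h⁻¹ for the L and Z made per E standing: E's turnover, a net ratio averaged over that stretch and no constant, being higher than the 1.86 h⁻¹ of the later stretch. We commit to 21.9% for east, 6.5 percentage points above north-west, and reckon neither fed flask by hand.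

The forecast gave 16% for north-west, 32% for east, 25% for south-west and 24% for west, with east higher than our figure, and concluded “East is best.”

The flask gives 14.8% for north-west, 21.5% for east, 17.6% for south-west and 18.1% for west, so the best set-up is east.

    G + D ⇌ X + E (K = 0.161, k = 0.0331 L mol⁻¹ s⁻¹)
    E + D ⇌ X + L (K = 0.850, k = 0.0327 L mol⁻¹ s⁻¹)
    E + D → Z (k = 0.0382 L mol⁻¹ s⁻¹)

East's share means a turnover of 3.65 h⁻¹, against our 3.57 h⁻¹ from the beta readings. Taken per hour elapsed, the same ratio in closed north-west reads 5.76 h⁻¹. North-west is not at rest at 1.0 h: it still holds 43.2% G, 8.38% E, 13.0% L and 35.4% Z. Ten times as long, the ratio per hour elapsed reads 5.95 h⁻¹, and E's share has fallen to 1.65%.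

The readings come from a simulation from invented constants; scatter was added.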